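The numbers in the tables were generated by integration with constants of no real substance, noise included.

I decided to carry one number from Friday's run to the new flask, reckoned so that time dropped out.

- Friday's: substrate 2.8 M; gas 200 mM (held); run made earlier
- flask: substrate 2.0 M; gas 200 mM (held); time 30 h

Friday's run (percent of the substrate charged)

| time / h | substrate / % | product / % |
|---|---|---|
| 1.33 | 16.2 | 23.3 |
| 2.50 | 3.5 | 44.1 |
| 5.00 | 0 | 67.6 |
| 10.0 | 0 | 77.2 |
| 20.0 | 0 | 77.1 |

(scatter of a reading: 0.5 percentage points)

- at the start none of the gas is in solution
- the reaction counts as stopped when no species that holds the substrate changes by six tenths of a point or more over the second half of the time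

- which holds at 30 h: what has brought the reaction to rest, or that it has not come to rest (it is still moving / forward and back rates have come level / all of the substrate has reacted)
- conversion of substrate at 30 h
- amount of product at 30 h, in percent of the substrate charged

I read a ladder of times off Friday's run. On the fastest rung the substrate fell at 1.37 h⁻¹, a half-life of 0.506 h. On the next, the product closed on its plateau at 0.498 h⁻¹, a half-life of 1.39 h, longer than the substrate's, so I expected the charge to wait in an unseen intermediate first. The 30 h asked of the new flask is far longer again, about 21.6 of those half-lives, so I expected a still mixture there.

What stands in that mixture is a matter of split, not of speed. Friday's plateau gave 3.37, which I took as my branch ratio, the selectivity factor: product at rest over the remainder of the charge. If both branches draw on the intermediate in the same order, it divides the rate into product by the rate elsewhere, so time cancels. With the gas held at the same 200 mM, I kept this reading for the new flask, and my estimate for it was 77.1% of its charge as product.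

The forecast said all of the substrate has reacted, with conversion 100% and product 77%, holding that “First-order steps make the yield independent of concentration”.

The flask gave all of the substrate has reacted, with conversion 100% and product 77.5%, so the forecast held.

    substrate → intermediate (k = 0.0230 min⁻¹)
    partner + intermediate → product (k = 0.0330 M⁻¹ min⁻¹)
    intermediate → decomposed reagent (k = 0.00190 min⁻¹)
    gas ⇌ partner, rate k4*(csat - [partner]) (kL = 3.80 min⁻¹)

At 0.502 h the intermediate in this flask had a half-life of 1.8 h by the step with partner against 6.1 h by decomposition, a rate ratio of 3.4. Partner in this flask stood at 0.199 M after 3.00 h and 0.200 M after 15.0 h, and at that level the step with partner is pseudo-first-order in intermediate.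

The same flask read at 8.0 h still held 2.71% as intermediate. My share, applied to the part of the charge that had left the intermediate, gives 75.0% as product, and the computed value is 75.4%.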